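**Plan**
- Retrosynthesis: the two benzyl ethers on ring B come off last. Ring C is then cut at C4–C4a (acyl–arene bond), which opens the flavone to an E 3-aryl-3-aryloxy-2-methoxyacrylic acid.
- That acid is cut at the vinylic C2–O1 bond (3,5-dimethoxyphenoxide plus an enol triflate), at C2–C3 (aldol of methyl methoxyacetate with the ring B aldehyde) and at C1'–CHO (formylation of dibenzylated methoxyhydroquinone).
- Forward: ring B is protected and formylated, the C2–C3–C4 chain is added by aldol and oxidation, ring A is hung on through O1, and ring C closes last. Hydrogenolysis then frees the 2',5'-diol.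
- Enabling feature: in the 3,5-dimethoxyphenoxy group the two carbons ortho to O1 (future C4a and C8) are mirror images of each other. Each is activated by O1 and by both methoxy groups (future 5-OMe and 7-OMe), so closure at C4–C4a can go only one way.
- Stereochemistry: the target has no stereocentre. The only stereo-element on the way is the E alkene (carboxyl cis to the aryloxy group), set by O-triflation of a chelated enolate and retentive vinylic substitution.

Key step: step 8

Remark: the aldol product is carried as a racemic syn/anti mixture because both centres vanish on oxidation and enol triflation; the enol triflate, the aryloxyacrylate and the acid are drawn as the E isomers expected from the chelated sodium enolate and a retentive addition–elimination, and any Z isomer would be removed by chromatography at the ester stage.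

Step 1
Reactants: 1 methoxyhydroquinone (2-methoxybenzene-1,4-diol)
Product: 2 1,4-bis(benzyloxy)-2-methoxybenzene
Conditions: BnBr (2.3 equiv), K2CO3, DMF, 60 °C, N2
Reagents that add atoms: benzyl bromide, BrCc1ccccc1
Why: Williamson etherification of both phenols under carbonate base is routine, and benzyl ethers are chosen because they should survive enolate, hydroxide and trifluoroacetic anhydride conditions yet fall to hydrogenolysis at the end.

Step 2
Reactants: 2 1,4-bis(benzyloxy)-2-methoxybenzene
Product: 4 2,5-bis(benzyloxy)-4-methoxybenzaldehyde, via iminium chloride 3 (not isolated)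
Conditions: POCl3, DMF, 0 → 70 °C; then H2O, 0 °C → rt
Reagents that add atoms: N,N-dimethylformamide, CN(C)C=O; water, O
Why: Vilsmeier–Haack formylation should strike the single ring position that is para to an alkoxy group (para to the methoxy, ortho to a benzyloxy), as 1,2,4-trialkoxybenzenes do, and the iminium salt is hydrolysed to the aldehyde on aqueous quench.

Step 3
Reactants: 4 2,5-bis(benzyloxy)-4-methoxybenzaldehyde; 5 methyl methoxyacetate
Product: 8 methyl 3-[2,5-bis(benzyloxy)-4-methoxyphenyl]-3-hydroxy-2-methoxypropanoate, via lithium enolate 6 (not isolated), via lithium aldolate 7 (not isolated)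
Conditions: 5, LiN(iPr)2 (LDA), THF, −78 °C; then 4, −78 °C; aq NH4Cl
Reagents that add atoms: none
Why: Aldol addition of a preformed lithium enolate of an α-alkoxy ester to a non-enolisable aryl aldehyde at −78 °C is reliable; the two new stereocentres form without control (racemic syn/anti mixture), which is acceptable because steps 4 and 5 erase both.

Step 4
Reactants: 8 methyl 3-[2,5-bis(benzyloxy)-4-methoxyphenyl]-3-hydroxy-2-methoxypropanoate
Product: 9 methyl 3-[2,5-bis(benzyloxy)-4-methoxyphenyl]-2-methoxy-3-oxopropanoate
Conditions: Dess–Martin periodinane, CH2Cl2, 0 °C → rt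
Reagents that add atoms: none
Why: Dess–Martin oxidation of a secondary benzylic alcohol runs under near-neutral conditions that should avoid retro-aldol cleavage, and both diastereomers converge on one racemic β-keto ester.

Step 5
Reactants: 9 methyl 3-[2,5-bis(benzyloxy)-4-methoxyphenyl]-2-methoxy-3-oxopropanoate
Product: 11 methyl (E)-3-[2,5-bis(benzyloxy)-4-methoxyphenyl]-2-methoxy-3-{[(trifluoromethyl)sulfonyl]oxy}prop-2-enoate, via sodium enolate 10 (not isolated)
Conditions: NaH, Et2O, 0 °C; then Tf2O, −78 → 0 °C
Reagents that add atoms: trifluoromethanesulfonic anhydride, O=S(=O)(OS(=O)(=O)C(F)(F)F)C(F)(F)F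
Why: O-sulfonylation of the sodium chelate enolate of a β-keto ester with Tf2O is the standard entry to β-triflyloxy acrylates, and the chelate should place the triflate cis to the ester, which is the E alkene here.

Step 6
Reactants: 11 methyl (E)-3-[2,5-bis(benzyloxy)-4-methoxyphenyl]-2-methoxy-3-{[(trifluoromethyl)sulfonyl]oxy}prop-2-enoate; 12 3,5-dimethoxyphenol
Product: 13 methyl (E)-3-[2,5-bis(benzyloxy)-4-methoxyphenyl]-3-(3,5-dimethoxyphenoxy)-2-methoxyprop-2-enoate
Conditions: Cs2CO3, MeCN, rt → 50 °C
Reagents that add atoms: none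
Why: Nucleophilic vinylic substitution by addition–elimination: the phenoxide formed with Cs2CO3 adds to the β-carbon of the β-triflyloxy acrylate, the ester stabilises the carbanion and triflate leaves, a well-used way to β-aryloxy acrylates that normally goes with retention and so should leave the aryloxy group cis to the ester.

Step 7
Reactants: 13 methyl (E)-3-[2,5-bis(benzyloxy)-4-methoxyphenyl]-3-(3,5-dimethoxyphenoxy)-2-methoxyprop-2-enoate
Product: 15 (E)-3-[2,5-bis(benzyloxy)-4-methoxyphenyl]-3-(3,5-dimethoxyphenoxy)-2-methoxyprop-2-enoic acid, via lithium carboxylate 14 (not isolated)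
Conditions: LiOH, THF/MeOH/H2O, 40 °C; then 1 M HCl, 0 °C, pH 3
Reagents that add atoms: lithium hydroxide, [Li+].[OH-]
Why: Saponification of a methyl ester by acyl–oxygen cleavage, as is standard for β-aryloxycinnamic esters, should leave the benzyl ethers and the alkene geometry untouched, and cold acidification to pH 3 spares the acid-labile enol ether.

Step 8
Reactants: 15 (E)-3-[2,5-bis(benzyloxy)-4-methoxyphenyl]-3-(3,5-dimethoxyphenoxy)-2-methoxyprop-2-enoic acid
Product: 17 2-[2,5-bis(benzyloxy)-4-methoxyphenyl]-3,5,7-trimethoxy-4H-chromen-4-one, via mixed anhydride 16 (not isolated)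
Conditions: (CF3CO)2O (1.5 equiv), CH2Cl2, 0 °C → rt
Reagents that add atoms: none
Why: Trifluoroacetic anhydride turns the acid into mixed anhydride 16, whose acyl carbon becomes acylium-like as trifluoroacetate leaves and is attacked by an ortho carbon of the aryloxy ring, after which proton loss restores ring A; this is an intramolecular Friedel–Crafts acylation, the reaction type long used to close β-aryloxycinnamic acids to flavones under acid. Ring C closes by a 6-exo-trig attack on the acyl carbon, forming C4–C4a. No stereocentre is created. Regioselectivity on ring A needs no control because the 3,5-dimethoxyphenoxy group has a mirror plane through its C1 and C4, so the two ortho carbons are identical, and each lies ortho to the ether oxygen, ortho to one methoxy and para to the other, which makes it the most electron-rich arene carbon in the molecule. Chemoselectivity over reaction on ring B (five-membered indenone closure at C6' or lactonisation at the 2'-benzyloxy oxygen) is secured by the E geometry that holds the carboxyl beside the aryloxy ring, by the preference for the six-membered closure, and by the much weaker activation of C6'; a small excess of anhydride at 0 °C should keep intermolecular trifluoroacetylation and benzyl ether cleavage in check.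

Step 9
Reactants: 17 2-[2,5-bis(benzyloxy)-4-methoxyphenyl]-3,5,7-trimethoxy-4H-chromen-4-one
Product: 18 5-O-methyloxyayanin-A, 2-(2,5-dihydroxy-4-methoxyphenyl)-3,5,7-trimethoxy-4H-chromen-4-one
Conditions: H2 (1 atm), Pd/C (palladium on carbon), EtOAc/MeOH, rt; work-up under argon
Reagents that add atoms: none
Why: Hydrogenolysis of aryl benzyl ethers over Pd/C at atmospheric pressure is selective, the tetrasubstituted vinylogous-ester C2=C3 bond of the chromone should not be reduced under these conditions, and work-up under inert gas protects the freed hydroquinone from oxidation.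

**Compound list**
1 | methoxyhydroquinone (2-methoxybenzene-1,4-diol) | COc1cc(O)ccc1O | starting material
2 | 1,4-bis(benzyloxy)-2-methoxybenzene | COc1cc(OCc2ccccc2)ccc1OCc1ccccc1 | intermediate
3 | N-{[2,5-bis(benzyloxy)-4-methoxyphenyl]methylidene}-N-methylmethanaminium chloride | COc1cc(OCc2ccccc2)c(C=[N+](C)C)cc1OCc1ccccc1.[Cl-] | intermediate (not isolated)
4 | 2,5-bis(benzyloxy)-4-methoxybenzaldehyde | COc1cc(OCc2ccccc2)c(C=O)cc1OCc1ccccc1 | intermediate
5 | methyl methoxyacetate | COCC(=O)OC | starting material
6 | lithium (E)-1,2-dimethoxyethen-1-olate (chelated enolate of 5, C2 methoxy cis to O–Li) | [Li+].CO/C=C(\[O-])OC | intermediate (not isolated)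
7 | lithium alkoxide of 8 (racemic syn/anti mixture) | [Li+].COC(C(=O)OC)C([O-])c1cc(OCc2ccccc2)c(OC)cc1OCc1ccccc1 | intermediate (not isolated)
8 | methyl 3-[2,5-bis(benzyloxy)-4-methoxyphenyl]-3-hydroxy-2-methoxypropanoate (racemic syn/anti mixture) | COC(C(=O)OC)C(O)c1cc(OCc2ccccc2)c(OC)cc1OCc1ccccc1 | intermediate
9 | methyl 3-[2,5-bis(benzyloxy)-4-methoxyphenyl]-2-methoxy-3-oxopropanoate (racemic) | COC(C(=O)OC)C(=O)c1cc(OCc2ccccc2)c(OC)cc1OCc1ccccc1 | intermediate
10 | sodium (E)-1-[2,5-bis(benzyloxy)-4-methoxyphenyl]-2,3-dimethoxy-3-oxoprop-1-en-1-olate (O–Na cis to the ester) | [Na+].COC(=O)/C(OC)=C(\[O-])c1cc(OCc2ccccc2)c(OC)cc1OCc1ccccc1 | intermediate (not isolated)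
11 | methyl (E)-3-[2,5-bis(benzyloxy)-4-methoxyphenyl]-2-methoxy-3-{[(trifluoromethyl)sulfonyl]oxy}prop-2-enoate | COC(=O)/C(OC)=C(\OS(=O)(=O)C(F)(F)F)c1cc(OCc2ccccc2)c(OC)cc1OCc1ccccc1 | intermediate
12 | 3,5-dimethoxyphenol | COc1cc(O)cc(OC)c1 | starting material
13 | methyl (E)-3-[2,5-bis(benzyloxy)-4-methoxyphenyl]-3-(3,5-dimethoxyphenoxy)-2-methoxyprop-2-enoate | COC(=O)/C(OC)=C(\Oc1cc(OC)cc(OC)c1)c1cc(OCc2ccccc2)c(OC)cc1OCc1ccccc1 | intermediate
14 | lithium (E)-3-[2,5-bis(benzyloxy)-4-methoxyphenyl]-3-(3,5-dimethoxyphenoxy)-2-methoxyprop-2-enoate | [Li+].[O-]C(=O)/C(OC)=C(\Oc1cc(OC)cc(OC)c1)c1cc(OCc2ccccc2)c(OC)cc1OCc1ccccc1 | intermediate (not isolated)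
15 | (E)-3-[2,5-bis(benzyloxy)-4-methoxyphenyl]-3-(3,5-dimethoxyphenoxy)-2-methoxyprop-2-enoic acid | OC(=O)/C(OC)=C(\Oc1cc(OC)cc(OC)c1)c1cc(OCc2ccccc2)c(OC)cc1OCc1ccccc1 | intermediate
16 | mixed anhydride of 15 with trifluoroacetic acid (E) | O=C(OC(=O)C(F)(F)F)/C(OC)=C(\Oc1cc(OC)cc(OC)c1)c1cc(OCc2ccccc2)c(OC)cc1OCc1ccccc1 | intermediate (not isolated)
17 | 2-[2,5-bis(benzyloxy)-4-methoxyphenyl]-3,5,7-trimethoxy-4H-chromen-4-one | COc1cc(OC)c2c(=O)c(OC)c(-c3cc(OCc4ccccc4)c(OC)cc3OCc3ccccc3)oc2c1 | intermediate
18 | 5-O-methyloxyayanin-A, 2-(2,5-dihydroxy-4-methoxyphenyl)-3,5,7-trimethoxy-4H-chromen-4-one | COc1cc(OC)c2c(=O)c(OC)c(-c3cc(O)c(OC)cc3O)oc2c1 | target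

**Step count**
Total steps: 9. Longest linear sequence: 9 steps (1 → 18); 5 and 12 enter as bought building blocks.

**Steps most likely to fail**

Step 6. What may go wrong: triflyl transfer, in which the phenoxide attacks the sulfonyl sulfur and not the vinylic carbon, so that the enolate of the keto ester is returned. Alternatively, addition to the β-carbon may be too slow, because that carbon carries an electron-rich aryl group and sits next to the α-methoxy donor. The fallback sets out from 11 (with 12) and comes back at 13. It makes the same C–O bond by palladium-catalysed cross-coupling in place of uncatalysed substitution: Pd2(dba)3 (tris(dibenzylideneacetone)dipalladium), 2-(di-tert-butylphosphino)biphenyl, K3PO4, toluene, 90 °C. Oxidative addition of zerovalent palladium into the C–OTf bond, followed by C–O reductive elimination, does not depend on the electrophilicity of the acrylate. The weak base in a non-polar medium should also disfavour attack at sulfur. This is the known coupling of enol triflates with phenols; no new compound arises on this path (entry F0).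

Step 8. What may go wrong: acid-induced E/Z equilibration of the push–pull alkene, followed by closure of the Z acid onto ring B (lactonisation at the 2'-benzyloxy oxygen with loss of the benzyl group). Trifluoroacetylation of ring A may also compete with ring closure, or the enol ether may be cleaved by protonation. The fallback closes ring C the other way round, at O1–C2, by a Baker–Venkataraman sequence. It sets out from aldehyde 4 and phenol 12 and comes back at 17. Pinnick oxidation of 4 (NaClO2, NaH2PO4, 2-methyl-2-butene, t-BuOH/H2O) would give 2,5-bis(benzyloxy)-4-methoxybenzoic acid F1. Friedel–Crafts acylation of 12 with methoxyacetyl chloride ortho to the hydroxyl (AlCl3, CH2Cl2, 0 °C) would give 1-(2-hydroxy-4,6-dimethoxyphenyl)-2-methoxyethan-1-one F2. Esterification of F2 with F1 (EDC·HCl, DMAP, CH2Cl2) would give 3,5-dimethoxy-2-(methoxyacetyl)phenyl 2,5-bis(benzyloxy)-4-methoxybenzoate F3. Base-induced acyl migration (LiN(SiMe3)2, THF, −78 → 0 °C) would give 1-[2,5-bis(benzyloxy)-4-methoxyphenyl]-3-(2-hydroxy-4,6-dimethoxyphenyl)-2-methoxypropane-1,3-dione F4. Cyclodehydration of F4 (catalytic TsOH, toluene, 80 °C) would then close the pyranone to 17.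

Step 7. What may go wrong: hydroxide adds to the β-carbon and expels the aryloxide (the reverse of step 6), or the hindered tetrasubstituted ester resists hydrolysis. The fallback carries the carboxyl as a tert-butyl ester, which is removed by acid without any nucleophile. It sets out from aldehyde 4 and comes back at 15. Aldol addition of purchased tert-butyl methoxyacetate (LiN(iPr)2, THF, −78 °C) would give tert-butyl 3-[2,5-bis(benzyloxy)-4-methoxyphenyl]-3-hydroxy-2-methoxypropanoate F5. Dess–Martin oxidation would give tert-butyl 3-[2,5-bis(benzyloxy)-4-methoxyphenyl]-2-methoxy-3-oxopropanoate F6. NaH then Tf2O would give tert-butyl (E)-3-[2,5-bis(benzyloxy)-4-methoxyphenyl]-2-methoxy-3-{[(trifluoromethyl)sulfonyl]oxy}prop-2-enoate F7. Substitution with 12 (Cs2CO3, MeCN) would give tert-butyl (E)-3-[2,5-bis(benzyloxy)-4-methoxyphenyl]-3-(3,5-dimethoxyphenoxy)-2-methoxyprop-2-enoate F8. CF3CO2H in CH2Cl2 at 0 °C, with loss of isobutene, would then deliver acid 15, which can be treated with the anhydride of step 8 in the same flask.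

**Further compounds**
F0 | step 6 | none | none
F1 | step 8 | 2,5-bis(benzyloxy)-4-methoxybenzoic acid | OC(=O)c1cc(OCc2ccccc2)c(OC)cc1OCc1ccccc1
F2 | step 8 | 1-(2-hydroxy-4,6-dimethoxyphenyl)-2-methoxyethan-1-one | COCC(=O)c1c(O)cc(OC)cc1OC
F3 | step 8 | 3,5-dimethoxy-2-(methoxyacetyl)phenyl 2,5-bis(benzyloxy)-4-methoxybenzoate | COCC(=O)c1c(OC(=O)c2cc(OCc3ccccc3)c(OC)cc2OCc2ccccc2)cc(OC)cc1OC
F4 | step 8 | 1-[2,5-bis(benzyloxy)-4-methoxyphenyl]-3-(2-hydroxy-4,6-dimethoxyphenyl)-2-methoxypropane-1,3-dione (racemic) | COC(C(=O)c1c(O)cc(OC)cc1OC)C(=O)c1cc(OCc2ccccc2)c(OC)cc1OCc1ccccc1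
F5 | step 7 | tert-butyl 3-[2,5-bis(benzyloxy)-4-methoxyphenyl]-3-hydroxy-2-methoxypropanoate (racemic syn/anti mixture) | COC(C(=O)OC(C)(C)C)C(O)c1cc(OCc2ccccc2)c(OC)cc1OCc1ccccc1
F6 | step 7 | tert-butyl 3-[2,5-bis(benzyloxy)-4-methoxyphenyl]-2-methoxy-3-oxopropanoate (racemic) | COC(C(=O)OC(C)(C)C)C(=O)c1cc(OCc2ccccc2)c(OC)cc1OCc1ccccc1
F7 | step 7 | tert-butyl (E)-3-[2,5-bis(benzyloxy)-4-methoxyphenyl]-2-methoxy-3-{[(trifluoromethyl)sulfonyl]oxy}prop-2-enoate | CC(C)(C)OC(=O)/C(OC)=C(\OS(=O)(=O)C(F)(F)F)c1cc(OCc2ccccc2)c(OC)cc1OCc1ccccc1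
F8 | step 7 | tert-butyl (E)-3-[2,5-bis(benzyloxy)-4-methoxyphenyl]-3-(3,5-dimethoxyphenoxy)-2-methoxyprop-2-enoate | CC(C)(C)OC(=O)/C(OC)=C(\Oc1cc(OC)cc(OC)c1)c1cc(OCc2ccccc2)c(OC)cc1OCc1ccccc1
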